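The tetralin is cut at C3–C4 and C2–C3, so that C3 arrives as the central carbon of a malonate. Because the ring A hydroxyl on C7 lies para to C4a, unmasking it lets a benzylic ester on C4 leave and turns C4 into the exocyclic carbon of a p-quinone methide; the malonate adds there and its anion then opens a terminal oxirane at C2 with inversion, closing ring B and releasing the C2 hydroxymethyl group in one flask. The precursor is an enantiopure diarylmethyl oxirane holding C1 and C2, with a silyl-masked ring A phenol para to a pivaloyloxymethyl group. C3 is fixed later by equilibrating a ring ester beside a silylated hydroxymethyl group.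

Key step: step 10

Remark: locants follow the tetralin numbering of the target (aryl on C1); the enantiomer of each chiral catalyst in steps 7 and 8 is taken from its established facial preference so that the configurations written result.

Abbreviations in names: Ar1 = 4-methoxy-2-(pivaloyloxymethyl)-5-(triisopropylsilyloxy)phenyl; Ar2 = 4-benzyloxy-3,5-dimethoxyphenyl.

Step 1
Reactants: 1 2-bromo-4-hydroxy-5-methoxybenzaldehyde (6-bromovanillin)
Product: 2 2-bromo-5-methoxy-4-(triisopropylsilyloxy)benzaldehyde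
Conditions: i-Pr3SiCl, imidazole, DMF, rt
Reagents that add atoms: chlorotriisopropylsilane CC(C)[Si](Cl)(C(C)C)C(C)C
Why: Imidazole-promoted O-silylation of the acidic phenol should be clean, and the bulky triisopropylsilyl group is chosen because it must resist mild base until fluoride removes it in step 10.

Step 2
Reactants: 2 silylated bromo aldehyde
Product: 3 [2-bromo-5-methoxy-4-(triisopropylsilyloxy)phenyl]methanol
Conditions: NaBH4, THF/MeOH 4:1, 0 °C
Reagents that add atoms: none
Why: Borohydride reduction of the aryl aldehyde should give the benzylic alcohol without touching the aryl bromide or the silyl ether.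

Step 3
Reactants: 3 benzylic alcohol
Product: 4 2-bromo-5-methoxy-4-(triisopropylsilyloxy)benzyl pivalate
Conditions: t-BuCOCl, pyridine, DMAP (cat.), CH2Cl2, 0 °C to rt
Reagents that add atoms: pivaloyl chloride CC(C)(C)C(Cl)=O
Why: DMAP-catalysed acylation installs a hindered benzylic ester that stays inert until the para oxygen is unmasked, and it also prevents oxa-Michael closure onto the enal made in step 4.

Step 4
Reactants: 4 aryl bromide; 5 acrolein diethyl acetal
Product: 7 (E)-3-Ar1-prop-2-enal, via cinnamaldehyde diethyl acetal 6 (not isolated)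
Conditions: Pd(OAc)2 (3 mol %), n-Bu4NOAc, K2CO3, KCl, DMF, 90 °C; then 2 M HCl, rt
Reagents that add atoms: water O
Why: Heck reaction under ligand-free acetate/carbonate conditions, in which zerovalent palladium inserts into the C–Br bond, the aryl group adds to the terminal alkene carbon and β-hydride elimination towards the ring gives the E-alkene, the acetal masking the aldehyde until dilute acid hydrolyses it.

Step 5
Reactants: 8 4-bromo-2,6-dimethoxyphenol
Product: 9 2-benzyloxy-5-bromo-1,3-dimethoxybenzene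
Conditions: BnBr, K2CO3, DMF, rt
Reagents that add atoms: benzyl bromide BrCc1ccccc1
Why: Williamson ether synthesis on the phenoxide should proceed normally and gives a phenol mask that lasts to the final hydrogenolysis.

Step 6
Reactants: 9 aryl bromide
Product: 12 (4-benzyloxy-3,5-dimethoxyphenyl)boronic acid, via aryllithium 10 (not isolated), via lithium aryltriisopropoxyborate 11 (not isolated)
Conditions: n-BuLi, THF, −78 °C; B(Oi-Pr)3, −78 °C to rt; 1 M HCl
Reagents that add atoms: triisopropyl borate CC(C)OB(OC(C)C)OC(C)C; water O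
Why: Bromine–lithium exchange followed by borylation with a trialkyl borate and hydrolysis is the standard route to an arylboronic acid and tolerates the three ether groups.

Step 7
Reactants: 7 enal; 12 arylboronic acid
Product: 13 (S)-3-Ar2-3-Ar1-propanal
Conditions: 12 (2 equiv), [RhCl(C2H4)2]2 (2.5 mol %), chiral 2,5-diphenylbicyclo[2.2.2]octa-2,5-diene (5.5 mol %), KOH (10 mol %), dioxane/H2O 10:1, 30 °C
Reagents that add atoms: none
Why: Rhodium-catalysed asymmetric 1,4-addition of an arylboronic acid to an enal (Hayashi–Miyaura reaction), in which an aryl complex of monovalent rhodium inserts the alkene and is protonated off, the chiral diene selecting the enal face so that C1 is set as S while the nearly neutral hydroxorhodium conditions spare the silyl ether.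

Step 8
Reactants: 13 (S)-3,3-diarylpropanal
Product: 15 (2S,3S)-2-chloro-3-Ar2-3-Ar1-propan-1-ol, via alpha-chloro aldehyde 14 (not isolated)
Conditions: N-chlorosuccinimide, trans-2,5-diphenylpyrrolidine (10 mol %), CH2Cl2, 0 °C to rt; then NaBH4, MeOH, 0 °C
Reagents that add atoms: N-chlorosuccinimide O=C1CCC(=O)N1Cl
Why: Enamine-catalysed α-chlorination of an aldehyde, in which the C2-symmetric pyrrolidine shields one enamine face and should set the 2S chloride under catalyst control, and immediate borohydride reduction prevents epimerisation of the chloro aldehyde.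

Step 9
Reactants: 15 chlorohydrin
Product: 16 (R)-2-[(S)-Ar2(Ar1)methyl]oxirane
Conditions: NaH, THF, 0 °C to rt
Reagents that add atoms: none
Why: Intramolecular Williamson reaction (3-exo-tet SN2) of the primary alkoxide displaces chloride with inversion at C2 to give the R oxirane, under a non-nucleophilic base that leaves the aryl silyl ether and pivalate alone.

Step 10
Reactants: 16 diarylmethyl oxirane; 17 di-tert-butyl malonate
Product: 21 di-tert-butyl (1S,2R)-1-Ar2-7-hydroxy-2-(hydroxymethyl)-6-methoxytetralin-3,3-dicarboxylate, via free phenol 18 (not isolated), via para-quinone methide 19 (not isolated), via open-chain malonate adduct 20 (not isolated)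
Conditions: 17 (2 equiv), Cs2CO3 (2.5 equiv), CsF (1.2 equiv), DMF, 0 °C to rt, then 50 °C; aq NH4Cl
Reagents that add atoms: none
Why: Fluoride cleaves the aryl silyl ether, the phenoxide of 18 expels pivalate by 1,6-elimination to give quinone methide 19, the cesium malonate adds to its exocyclic carbon (C3–C4) and re-aromatises ring A to 20, and the resulting tertiary malonate carbanion opens the oxirane at its inner carbon (C2–C3). The closest known reactions are the 1,6-conjugate addition of malonates to p-quinone methides generated in situ from p-silyloxybenzyl esters and the intramolecular alkylation of malonate anions by epoxides. Ring B closes in the 6-exo-tet mode, the breaking C2–O bond lying outside the new ring, in preference to 7-endo attack at the CH2. C2 is the only stereocentre touched: backside attack on the R oxirane carbon places the CH2OH group trans to the C1 aryl group (the descriptor stays R only because the priorities change), and C1 is a spectator. The step needs exo over endo regioselectivity, which the shorter tether and the collinear trajectory at C2 should secure, and a single quinone methide, which is secured because only the ring A oxygen is unmasked and the other aryl ring has no benzylic leaving group. The excess malonate buffers the released alkoxide so that it should not attack the hindered tert-butyl esters.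

Step 11
Reactants: 21 phenol diester
Product: 22 di-tert-butyl (1S,2R)-7-benzyloxy-1-Ar2-2-(hydroxymethyl)-6-methoxytetralin-3,3-dicarboxylate
Conditions: BnBr, K2CO3, DMF, rt
Reagents that add atoms: benzyl bromide BrCc1ccccc1
Why: Williamson ether synthesis, selective because carbonate deprotonates only the phenol and not the primary alcohol.

Step 12
Reactants: 22 primary alcohol
Product: 23 di-tert-butyl (1S,2R)-7-benzyloxy-1-Ar2-2-[(tert-butyldiphenylsilyloxy)methyl]-6-methoxytetralin-3,3-dicarboxylate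
Conditions: t-BuPh2SiCl, imidazole, DMAP (cat.), DMF, rt to 40 °C
Reagents that add atoms: tert-butylchlorodiphenylsilane CC(C)(C)[Si](Cl)(c1ccccc1)c1ccccc1
Why: Imidazole-promoted O-silylation under neutral conditions caps the C2 hydroxymethyl group with a group that tolerates CF3CO2H and methoxide, so that no lactone can form once the C3 carboxyl is unmasked.

Step 13
Reactants: 23 silylated diester
Product: 25 (1S,2R,3RS)-7-benzyloxy-1-Ar2-2-[(tert-butyldiphenylsilyloxy)methyl]-6-methoxytetralin-3-carboxylic acid, via malonic acid 24 (not isolated)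
Conditions: CF3CO2H/CH2Cl2 1:4, 0 °C to rt; evaporate; pyridine, 100 °C
Reagents that add atoms: none
Why: Acidolysis of the tert-butyl esters with loss of isobutene gives malonic acid 24, which decarboxylates on heating through the usual cyclic transition state, C3 becoming a stereocentre here without control and being corrected in step 14.

Step 14
Reactants: 25 acid as C3 epimer mixture
Product: 27 methyl (1S,2R,3R)-7-benzyloxy-1-Ar2-2-[(tert-butyldiphenylsilyloxy)methyl]-6-methoxytetralin-3-carboxylate, via methyl ester epimer mixture 26 (not isolated)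
Conditions: MeI, K2CO3, DMF, rt; then NaOMe, MeOH/THF, 50 °C
Reagents that add atoms: iodomethane CI
Why: Carboxylate O-alkylation followed by methoxide-mediated epimerisation through the ester enolate should move C3 to the 2,3-trans arrangement in which aryl, CH2OSi and CO2Me are all equatorial, an equilibration that is run on the open ester because the lactone of this ring system prefers the cis fusion and would give the wrong C3 epimer.

Step 15
Reactants: 27 trans methyl ester
Product: 28 [(1S,2R,3R)-7-benzyloxy-1-Ar2-2-[(tert-butyldiphenylsilyloxy)methyl]-6-methoxytetralin-3-yl]methanol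
Conditions: LiAlH4, THF, 0 °C
Reagents that add atoms: none
Why: Hydride reduction of the ester to the primary alcohol does not touch C3 and leaves benzyl and silyl ethers intact at this temperature.

Step 16
Reactants: 28 mono-silylated diol
Product: 29 [(1S,2R,3R)-7-benzyloxy-1-Ar2-6-methoxytetralin-2,3-diyl]dimethanol
Conditions: n-Bu4NF, THF, rt
Reagents that add atoms: none
Why: Fluoride-mediated desilylation frees the second primary alcohol while both phenols remain benzylated.

Step 17
Reactants: 29 diol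
Product: 30 [(1S,2R,3R)-7-benzyloxy-1-Ar2-6-methoxytetralin-2,3-diyl]bis(methylene) diacetate
Conditions: Ac2O, pyridine, DMAP (cat.), CH2Cl2, rt
Reagents that add atoms: acetic anhydride CC(=O)OC(C)=O
Why: DMAP-catalysed acylation of the two primary alcohols is unambiguous because both phenols are still benzyl ethers.

Step 18
Reactants: 30 dibenzyl diacetate
Product: 31 [(1S,2R,3R)-3-(acetoxymethyl)-7-hydroxy-1-(4-hydroxy-3,5-dimethoxyphenyl)-6-methoxy-1,2,3,4-tetrahydronaphthalen-2-yl]methyl acetate (CNP0265800.1)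
Conditions: H2 (1 atm), 10% Pd/C, EtOAc, rt
Reagents that add atoms: none
Why: Catalytic hydrogenolysis cleaves both aryl benzyl ethers under neutral conditions that leave the primary acetates and the three stereocentres unchanged.

Compound list
1 | 2-bromo-4-hydroxy-5-methoxybenzaldehyde (6-bromovanillin) | COc1cc(C=O)c(Br)cc1O | starting material
2 | 2-bromo-5-methoxy-4-(triisopropylsilyloxy)benzaldehyde | COc1cc(C=O)c(Br)cc1O[Si](C(C)C)(C(C)C)C(C)C | intermediate
3 | [2-bromo-5-methoxy-4-(triisopropylsilyloxy)phenyl]methanol | COc1cc(CO)c(Br)cc1O[Si](C(C)C)(C(C)C)C(C)C | intermediate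
4 | 2-bromo-5-methoxy-4-(triisopropylsilyloxy)benzyl pivalate | COc1cc(COC(=O)C(C)(C)C)c(Br)cc1O[Si](C(C)C)(C(C)C)C(C)C | intermediate
5 | acrolein diethyl acetal (3,3-diethoxyprop-1-ene) | C=CC(OCC)OCC | starting material
6 | (E)-3-[4-methoxy-2-(pivaloyloxymethyl)-5-(triisopropylsilyloxy)phenyl]prop-2-enal diethyl acetal | COc1cc(COC(=O)C(C)(C)C)c(/C=C/C(OCC)OCC)cc1O[Si](C(C)C)(C(C)C)C(C)C | intermediate
7 | (E)-3-[4-methoxy-2-(pivaloyloxymethyl)-5-(triisopropylsilyloxy)phenyl]prop-2-enal | COc1cc(COC(=O)C(C)(C)C)c(/C=C/C=O)cc1O[Si](C(C)C)(C(C)C)C(C)C | intermediate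
8 | 4-bromo-2,6-dimethoxyphenol | COc1cc(Br)cc(OC)c1O | starting material
9 | 2-benzyloxy-5-bromo-1,3-dimethoxybenzene | COc1cc(Br)cc(OC)c1OCc1ccccc1 | intermediate
10 | (4-benzyloxy-3,5-dimethoxyphenyl)lithium | [Li]c1cc(OC)c(OCc2ccccc2)c(OC)c1 | intermediate
11 | lithium (4-benzyloxy-3,5-dimethoxyphenyl)triisopropoxyborate | [Li+].CC(C)O[B-](OC(C)C)(OC(C)C)c1cc(OC)c(OCc2ccccc2)c(OC)c1 | intermediate
12 | (4-benzyloxy-3,5-dimethoxyphenyl)boronic acid | OB(O)c1cc(OC)c(OCc2ccccc2)c(OC)c1 | intermediate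
13 | (S)-3-(4-benzyloxy-3,5-dimethoxyphenyl)-3-[4-methoxy-2-(pivaloyloxymethyl)-5-(triisopropylsilyloxy)phenyl]propanal | COc1cc(COC(=O)C(C)(C)C)c(cc1O[Si](C(C)C)(C(C)C)C(C)C)[C@H](c1cc(OC)c(OCc2ccccc2)c(OC)c1)CC=O | intermediate
14 | (2S,3S)-2-chloro-3-(4-benzyloxy-3,5-dimethoxyphenyl)-3-[4-methoxy-2-(pivaloyloxymethyl)-5-(triisopropylsilyloxy)phenyl]propanal | COc1cc(COC(=O)C(C)(C)C)c(cc1O[Si](C(C)C)(C(C)C)C(C)C)[C@H](c1cc(OC)c(OCc2ccccc2)c(OC)c1)[C@H](Cl)C=O | intermediate
15 | (2S,3S)-2-chloro-3-(4-benzyloxy-3,5-dimethoxyphenyl)-3-[4-methoxy-2-(pivaloyloxymethyl)-5-(triisopropylsilyloxy)phenyl]propan-1-ol | COc1cc(COC(=O)C(C)(C)C)c(cc1O[Si](C(C)C)(C(C)C)C(C)C)[C@H](c1cc(OC)c(OCc2ccccc2)c(OC)c1)[C@H](Cl)CO | intermediate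
16 | (R)-2-[(S)-(4-benzyloxy-3,5-dimethoxyphenyl)[4-methoxy-2-(pivaloyloxymethyl)-5-(triisopropylsilyloxy)phenyl]methyl]oxirane | COc1cc(COC(=O)C(C)(C)C)c(cc1O[Si](C(C)C)(C(C)C)C(C)C)[C@H](c1cc(OC)c(OCc2ccccc2)c(OC)c1)[C@@H]1CO1 | intermediate
17 | di-tert-butyl malonate | CC(C)(C)OC(=O)CC(=O)OC(C)(C)C | starting material
18 | (R)-2-[(S)-(4-benzyloxy-3,5-dimethoxyphenyl)[5-hydroxy-4-methoxy-2-(pivaloyloxymethyl)phenyl]methyl]oxirane | COc1cc(COC(=O)C(C)(C)C)c(cc1O)[C@H](c1cc(OC)c(OCc2ccccc2)c(OC)c1)[C@@H]1CO1 | intermediate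
19 | 2-methoxy-4-methylidene-5-[(S)-(4-benzyloxy-3,5-dimethoxyphenyl)((R)-oxiran-2-yl)methyl]cyclohexa-2,5-dien-1-one | COC1=CC(=C)C(=CC1=O)[C@H](c1cc(OC)c(OCc2ccccc2)c(OC)c1)[C@@H]1CO1 | intermediate
20 | di-tert-butyl 2-[2-[(S)-(4-benzyloxy-3,5-dimethoxyphenyl)((R)-oxiran-2-yl)methyl]-4-hydroxy-5-methoxybenzyl]malonate | COc1cc(CC(C(=O)OC(C)(C)C)C(=O)OC(C)(C)C)c(cc1O)[C@H](c1cc(OC)c(OCc2ccccc2)c(OC)c1)[C@@H]1CO1 | intermediate
21 | di-tert-butyl (1S,2R)-1-(4-benzyloxy-3,5-dimethoxyphenyl)-7-hydroxy-2-(hydroxymethyl)-6-methoxy-1,2-dihydronaphthalene-3,3(4H)-dicarboxylate | COc1cc2c(cc1O)[C@H](c1cc(OC)c(OCc3ccccc3)c(OC)c1)[C@@H](CO)C(C(=O)OC(C)(C)C)(C(=O)OC(C)(C)C)C2 | intermediate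
22 | di-tert-butyl (1S,2R)-7-benzyloxy-1-(4-benzyloxy-3,5-dimethoxyphenyl)-2-(hydroxymethyl)-6-methoxy-1,2-dihydronaphthalene-3,3(4H)-dicarboxylate | COc1cc2c(cc1OCc1ccccc1)[C@H](c1cc(OC)c(OCc3ccccc3)c(OC)c1)[C@@H](CO)C(C(=O)OC(C)(C)C)(C(=O)OC(C)(C)C)C2 | intermediate
23 | di-tert-butyl (1S,2R)-7-benzyloxy-1-(4-benzyloxy-3,5-dimethoxyphenyl)-2-[(tert-butyldiphenylsilyloxy)methyl]-6-methoxy-1,2-dihydronaphthalene-3,3(4H)-dicarboxylate | COc1cc2c(cc1OCc1ccccc1)[C@H](c1cc(OC)c(OCc3ccccc3)c(OC)c1)[C@@H](CO[Si](c1ccccc1)(c1ccccc1)C(C)(C)C)C(C(=O)OC(C)(C)C)(C(=O)OC(C)(C)C)C2 | intermediate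
24 | (1S,2R)-7-benzyloxy-1-(4-benzyloxy-3,5-dimethoxyphenyl)-2-[(tert-butyldiphenylsilyloxy)methyl]-6-methoxy-1,2-dihydronaphthalene-3,3(4H)-dicarboxylic acid | COc1cc2c(cc1OCc1ccccc1)[C@H](c1cc(OC)c(OCc3ccccc3)c(OC)c1)[C@@H](CO[Si](c1ccccc1)(c1ccccc1)C(C)(C)C)C(C(O)=O)(C(O)=O)C2 | intermediate
25 | (1S,2R,3RS)-7-benzyloxy-1-(4-benzyloxy-3,5-dimethoxyphenyl)-2-[(tert-butyldiphenylsilyloxy)methyl]-6-methoxy-1,2,3,4-tetrahydronaphthalene-3-carboxylic acid (C3 epimer mixture) | COc1cc2c(cc1OCc1ccccc1)[C@H](c1cc(OC)c(OCc3ccccc3)c(OC)c1)[C@@H](CO[Si](c1ccccc1)(c1ccccc1)C(C)(C)C)C(C(O)=O)C2 | intermediate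
26 | methyl ester of 25, (1S,2R,3RS), C3 epimer mixture | COc1cc2c(cc1OCc1ccccc1)[C@H](c1cc(OC)c(OCc3ccccc3)c(OC)c1)[C@@H](CO[Si](c1ccccc1)(c1ccccc1)C(C)(C)C)C(C(=O)OC)C2 | intermediate
27 | methyl (1S,2R,3R)-7-benzyloxy-1-(4-benzyloxy-3,5-dimethoxyphenyl)-2-[(tert-butyldiphenylsilyloxy)methyl]-6-methoxy-1,2,3,4-tetrahydronaphthalene-3-carboxylate | COc1cc2c(cc1OCc1ccccc1)[C@H](c1cc(OC)c(OCc3ccccc3)c(OC)c1)[C@@H](CO[Si](c1ccccc1)(c1ccccc1)C(C)(C)C)[C@H](C(=O)OC)C2 | intermediate
28 | [(1S,2R,3R)-7-benzyloxy-1-(4-benzyloxy-3,5-dimethoxyphenyl)-2-[(tert-butyldiphenylsilyloxy)methyl]-6-methoxy-1,2,3,4-tetrahydronaphthalen-3-yl]methanol | COc1cc2c(cc1OCc1ccccc1)[C@H](c1cc(OC)c(OCc3ccccc3)c(OC)c1)[C@@H](CO[Si](c1ccccc1)(c1ccccc1)C(C)(C)C)[C@H](CO)C2 | intermediate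
29 | [(1S,2R,3R)-7-benzyloxy-1-(4-benzyloxy-3,5-dimethoxyphenyl)-6-methoxy-1,2,3,4-tetrahydronaphthalene-2,3-diyl]dimethanol | COc1cc2c(cc1OCc1ccccc1)[C@H](c1cc(OC)c(OCc3ccccc3)c(OC)c1)[C@@H](CO)[C@H](CO)C2 | intermediate
30 | [(1S,2R,3R)-7-benzyloxy-1-(4-benzyloxy-3,5-dimethoxyphenyl)-6-methoxy-1,2,3,4-tetrahydronaphthalene-2,3-diyl]bis(methylene) diacetate | COc1cc2c(cc1OCc1ccccc1)[C@H](c1cc(OC)c(OCc3ccccc3)c(OC)c1)[C@@H](COC(C)=O)[C@H](COC(C)=O)C2 | intermediate
31 | [(1S,2R,3R)-3-(acetoxymethyl)-7-hydroxy-1-(4-hydroxy-3,5-dimethoxyphenyl)-6-methoxy-1,2,3,4-tetrahydronaphthalen-2-yl]methyl acetate | COc1cc2c(cc1O)[C@H](c1cc(OC)c(O)c(OC)c1)[C@@H](COC(C)=O)[C@H](COC(C)=O)C2 | target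

Total step count: 18. Longest linear sequence: 16 steps (from 1 through steps 1–4 and 7–18).

Steps most likely to fail

Step 10. The malonate carbanion may attack the terminal oxirane carbon (7-endo closure), or the oxirane may be opened intermolecularly by excess malonate, so that ring B does not close at C2. The fallback removes the regiochemical choice by placing a single leaving group on C2. Setting out from aldehyde 13, chlorination with the mirror-image pyrrolidine catalyst and N-chlorosuccinimide would give the (2R,3S)-2-chloro aldehyde F1, reduced in the same flask with NaBH4 to the (2R,3S)-chlorohydrin F2. Silylation with t-BuPh2SiCl and imidazole would give the silyl ether F3. Treatment with CsF, Cs2CO3 and malonate 17 in DMF would then unmask only the aryl silyl ether and form the chloro quinone methide F4 and, after 1,6-addition, the open-chain chloro malonate adduct F5. The carbanion of F5 would displace the secondary chloride with inversion (6-exo-tet malonate alkylation) to give the cyclised phenol F6. Benzylation of F6 (BnBr, K2CO3) returns to the route at 23.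

Step 8. The existing C1 centre may override the catalyst at the enamine (poor facial selectivity), or the hindered aldehyde may chlorinate slowly and the chloro aldehyde may epimerise before reduction. The fallback sets C2 by oxygenation instead of chlorination. From aldehyde 13, L-proline-catalysed α-aminoxylation with nitrosobenzene would give the (2R,3S)-2-(anilinooxy) aldehyde F7, reduced in the same flask with NaBH4 to the aminoxy alcohol F8. Cleavage of the N–O bond with Zn dust in AcOH/EtOH would give the (2R,3S)-1,2-diol F9, and selective sulfonylation of the primary hydroxyl (TsCl, Bu2SnO cat., Et3N) would give the monotosylate F10. NaH in THF would then close the oxirane with retention at C2 and return to the route at 16.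

Step 7. Competing 1,2-addition to the aldehyde, erosion of enantioselectivity with the ortho-substituted enal, or base-induced loss of the silyl group under the aqueous conditions may spoil the arylation. The fallback moves the asymmetric arylation to an ester acceptor. From bromide 4, Heck reaction with methyl acrylate (Pd(OAc)2, P(o-tol)3, Et3N, DMF) would give the methyl cinnamate F11. Chiral diene/rhodium-catalysed 1,4-addition of boronic acid 12, well established for cinnamate esters, would give the methyl (S)-3,3-diarylpropanoate F12. Reduction with i-Bu2AlH (1 equiv, CH2Cl2, −78 °C), under which the hindered pivalate should survive, returns to the route at 13.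

Further compounds
F1 | step 10 | (2R,3S)-2-chloro-3-(4-benzyloxy-3,5-dimethoxyphenyl)-3-[4-methoxy-2-(pivaloyloxymethyl)-5-(triisopropylsilyloxy)phenyl]propanal | COc1cc(COC(=O)C(C)(C)C)c(cc1O[Si](C(C)C)(C(C)C)C(C)C)[C@H](c1cc(OC)c(OCc2ccccc2)c(OC)c1)[C@@H](Cl)C=O
F2 | step 10 | (2R,3S)-2-chloro-3-(4-benzyloxy-3,5-dimethoxyphenyl)-3-[4-methoxy-2-(pivaloyloxymethyl)-5-(triisopropylsilyloxy)phenyl]propan-1-ol | COc1cc(COC(=O)C(C)(C)C)c(cc1O[Si](C(C)C)(C(C)C)C(C)C)[C@H](c1cc(OC)c(OCc2ccccc2)c(OC)c1)[C@@H](Cl)CO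
F3 | step 10 | tert-butyldiphenylsilyl ether of F2 | COc1cc(COC(=O)C(C)(C)C)c(cc1O[Si](C(C)C)(C(C)C)C(C)C)[C@H](c1cc(OC)c(OCc2ccccc2)c(OC)c1)[C@@H](Cl)CO[Si](c1ccccc1)(c1ccccc1)C(C)(C)C
F4 | step 10 | 2-methoxy-4-methylidene-5-[(1S,2R)-1-(4-benzyloxy-3,5-dimethoxyphenyl)-2-chloro-3-(tert-butyldiphenylsilyloxy)propyl]cyclohexa-2,5-dien-1-one | COC1=CC(=C)C(=CC1=O)[C@H](c1cc(OC)c(OCc2ccccc2)c(OC)c1)[C@@H](Cl)CO[Si](c1ccccc1)(c1ccccc1)C(C)(C)C
F5 | step 10 | di-tert-butyl 2-[2-[(1S,2R)-1-(4-benzyloxy-3,5-dimethoxyphenyl)-2-chloro-3-(tert-butyldiphenylsilyloxy)propyl]-4-hydroxy-5-methoxybenzyl]malonate | COc1cc(CC(C(=O)OC(C)(C)C)C(=O)OC(C)(C)C)c(cc1O)[C@H](c1cc(OC)c(OCc2ccccc2)c(OC)c1)[C@@H](Cl)CO[Si](c1ccccc1)(c1ccccc1)C(C)(C)C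
F6 | step 10 | di-tert-butyl (1S,2R)-1-(4-benzyloxy-3,5-dimethoxyphenyl)-2-[(tert-butyldiphenylsilyloxy)methyl]-7-hydroxy-6-methoxy-1,2-dihydronaphthalene-3,3(4H)-dicarboxylate | COc1cc2c(cc1O)[C@H](c1cc(OC)c(OCc3ccccc3)c(OC)c1)[C@@H](CO[Si](c1ccccc1)(c1ccccc1)C(C)(C)C)C(C(=O)OC(C)(C)C)(C(=O)OC(C)(C)C)C2
F7 | step 8 | (2R,3S)-2-(anilinooxy)-3-(4-benzyloxy-3,5-dimethoxyphenyl)-3-[4-methoxy-2-(pivaloyloxymethyl)-5-(triisopropylsilyloxy)phenyl]propanal | COc1cc(COC(=O)C(C)(C)C)c(cc1O[Si](C(C)C)(C(C)C)C(C)C)[C@H](c1cc(OC)c(OCc2ccccc2)c(OC)c1)[C@@H](ONc1ccccc1)C=O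
F8 | step 8 | (2R,3S)-2-(anilinooxy)-3-(4-benzyloxy-3,5-dimethoxyphenyl)-3-[4-methoxy-2-(pivaloyloxymethyl)-5-(triisopropylsilyloxy)phenyl]propan-1-ol | COc1cc(COC(=O)C(C)(C)C)c(cc1O[Si](C(C)C)(C(C)C)C(C)C)[C@H](c1cc(OC)c(OCc2ccccc2)c(OC)c1)[C@@H](ONc1ccccc1)CO
F9 | step 8 | (2R,3S)-3-(4-benzyloxy-3,5-dimethoxyphenyl)-3-[4-methoxy-2-(pivaloyloxymethyl)-5-(triisopropylsilyloxy)phenyl]propane-1,2-diol | COc1cc(COC(=O)C(C)(C)C)c(cc1O[Si](C(C)C)(C(C)C)C(C)C)[C@H](c1cc(OC)c(OCc2ccccc2)c(OC)c1)[C@@H](O)CO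
F10 | step 8 | 1-O-(p-toluenesulfonyl) derivative of F9 | COc1cc(COC(=O)C(C)(C)C)c(cc1O[Si](C(C)C)(C(C)C)C(C)C)[C@H](c1cc(OC)c(OCc2ccccc2)c(OC)c1)[C@@H](O)COS(=O)(=O)c1ccc(C)cc1
F11 | step 7 | methyl (E)-3-[4-methoxy-2-(pivaloyloxymethyl)-5-(triisopropylsilyloxy)phenyl]prop-2-enoate | COc1cc(COC(=O)C(C)(C)C)c(/C=C/C(=O)OC)cc1O[Si](C(C)C)(C(C)C)C(C)C
F12 | step 7 | methyl (S)-3-(4-benzyloxy-3,5-dimethoxyphenyl)-3-[4-methoxy-2-(pivaloyloxymethyl)-5-(triisopropylsilyloxy)phenyl]propanoate | COc1cc(COC(=O)C(C)(C)C)c(cc1O[Si](C(C)C)(C(C)C)C(C)C)[C@H](c1cc(OC)c(OCc2ccccc2)c(OC)c1)CC(=O)OC
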